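**Retrosynthetic overview**

1. Numbering as in germacranolides: C1 (furanone C=O), C2=C3, C3–O–C10 (furanone oxygen), C4(C15H3)=C5, C6 (lactone O), C7, C8 (ester O), C9 (OH), C10 (C14H3), C11(=C13H2)–C12(=O)–O–C6. The target is cut at O–C6 and at C11–C12 together: the lactone O–C12(=O) unit is taken out as CO2, which leaves the alkenylboronate/allylic benzoate 24.
2. Feature that allows this: in ring C (the γ-lactone) the oxygen sits on C6, which is allylic to the C4=C5 bond of the ten-membered ring (ionisable to an η3-allyl over C4–C5–C6), and C12 sits on C11, an sp2 carbon carrying the exocyclic C13 methylene (an alkenyl nucleophile). The lactone is therefore CO2 held between an allyl cation and an alkenyl anion.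
3. 24 ⇒ ten-membered hydroxy-ynone 23 (furanone by 5-endo addition of O10 to C3) ⇒ ring closure C1–C2 by intramolecular alkynylation of aldehyde 21.
4. Chain 17 ⇒ C6–C7 by allene diboration/allylboration, which also places boron on C11 and oxygen on C6: allenyl ester 12 + (Z)-enynal 14. 12 comes from 2-C-methyl-D-ribonolactone 1 (C1, C7–C10, C14), with C8 inverted by Mitsunobu esterification with acid 11.
5. Ring order: ten-membered carbocycle (step 15), furanone (step 16), α-methylene-γ-lactone (step 17); O-desilylation ends the route.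

Key step: step 17

Remark: 1, 11 and 13 are taken as commercial; all intermediates carry the numbering of the target.

**Route**

Step 1
Reactants: 1 2-C-methyl-D-ribono-1,4-lactone
Product: 2 3,5-di-O-TBS-2-C-methyl-D-ribono-1,4-lactone (tertiary O10–H free)
Conditions: TBSCl (2.5 equiv), imidazole, DMAP (cat.), DMF, 40 °C
Reagents that add atoms: tert-butyldimethylsilyl chloride, CC(C)(C)[Si](C)(C)Cl
Why: Silyl ether formation with TBSCl/imidazole should cap the primary (O7) and secondary (O9) hydroxyls and leave the hindered tertiary hydroxyl free; no stereocentre is touched.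

Step 2
Reactants: 2 3,5-di-O-TBS-2-C-methyl-D-ribono-1,4-lactone
Product: 3 3-O-TBS-2-C-methyl-D-ribono-1,4-lactone (C7–OH free)
Conditions: HF·pyridine, pyridine, THF, 0 °C
Reagents that add atoms: none
Why: Selective desilylation: buffered fluoride should cleave the primary silyl ether much faster than the hindered secondary one next to the quaternary carbon.

Step 3
Reactants: 3 3-O-TBS-2-C-methyl-D-ribono-1,4-lactone
Product: 4 C7 aldehyde of 3 (3-O-TBS-2-C-methyl-D-ribo-pentodialdono-1,4-lactone)
Conditions: Dess–Martin periodinane, pyridine, CH2Cl2, 0 °C to rt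
Reagents that add atoms: none
Why: Dess–Martin oxidation should convert the primary alcohol into the aldehyde under buffered conditions that do not epimerise C8 and leave the tertiary alcohol alone.

Step 4
Reactants: 4 C7 aldehyde of 3
Product: 5 ethynyl carbinol (C7H(OH)–C≡CH; both C7 epimers)
Conditions: HC≡CMgBr (2.5 equiv), THF, −78 °C; then aq. NH4Cl
Reagents that add atoms: ethynylmagnesium bromide, C#C[Mg]Br
Why: Grignard addition to the aldehyde should be much faster than to the lactone, whose neighbouring tertiary alkoxide forms first; the configuration of the new carbinol is irrelevant because step 5 erases it.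

Step 5
Reactants: 5 ethynyl carbinol
Product: 8 allenyl lactone (C7H=C11=C13H2 on C8), via sulfonylhydrazine adduct 6 (not isolated), via propargylic diazene 7 (not isolated)
Conditions: PPh3, DEAD, THF, −15 °C; then 2-nitrobenzenesulfonylhydrazide, −15 °C to rt
Reagents that add atoms: none
Why: Myers allene synthesis: Mitsunobu N-alkylation of the sulfonylhydrazide, loss of sulfinic acid and retro-ene loss of N2 from the diazene should give the terminal allene, which carries no new stereo-element.

Step 6
Reactants: 8 allenyl lactone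
Product: 9 allenyl triol (C1–OH, C8–OH, C10–OH; O9-TBS)
Conditions: LiBH4, THF, 0 °C to rt
Reagents that add atoms: none
Why: Borohydride reduction of the lactone should give the diol without touching the allene or the silyl ether.

Step 7
Reactants: 9 allenyl triol
Product: 10 C1/C10 acetonide of 9 (C8–OH free, D-ribo configuration)
Conditions: 2,2-dimethoxypropane, PPTS (cat.), CH2Cl2, rt
Reagents that add atoms: 2,2-dimethoxypropane, COC(C)(C)OC
Why: Under thermodynamic acetalisation the terminal 1,2-diol should form the five-membered acetonide in preference to six- or seven-membered alternatives, which leaves only the C8 hydroxyl free.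

Step 8
Reactants: 10 C1/C10 acetonide of 9; 11 (R)-2-methylbutanoic acid
Product: 12 allenyl ester (C8 (R)-2-methylbutanoate; C8, C9, C10 as in the target)
Conditions: PPh3, DIAD, toluene, 0 °C to rt
Reagents that add atoms: none
Why: Mitsunobu esterification proceeds by SN2 displacement of the activated C8 oxygen by the carboxylate, so it should invert the D-ribo C8 centre to the target configuration while installing the ester.

Step 9
Reactants: 13 (Z)-3-methylpent-2-en-4-yn-1-ol
Product: 14 (Z)-3-methylpent-2-en-4-ynal
Conditions: MnO2, CH2Cl2, rt, dark; used at once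
Reagents that add atoms: none
Why: MnO2 oxidation of the allylic alcohol should give the enal without touching the alkyne, and the Z geometry (the later C4=C5) is kept if the aldehyde is used immediately.

Step 10
Reactants: 12 allenyl ester; 14 (Z)-3-methylpent-2-en-4-ynal
Product: 17 syn homoallylic alcohol (6S,7S; C11(Bpin)=C13H2; C7 as in the target; C6 opposite to it), via bis(boronate) 15 (not isolated), via O-boryl adduct 16 (not isolated)
Conditions: B2pin2 (1.0 equiv), Pt(dba)2 (3 mol%), PCy3 (4 mol%), toluene, 50 °C; then 14, rt to 50 °C; aq. NH4Cl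
Reagents that add atoms: bis(pinacolato)diboron, CC1(C)OB(OC1(C)C)B1OC(C)(C)C(C)(C)O1
Why: Zerovalent-platinum-catalysed diboration should add both boryl groups syn to the terminal allene bond from the face away from C8 to give the (Z)-allylboronate 15, whose allylboration of 14 through a chair transition state gives the syn C6/C7 pair, with the aldehyde on the face of C7 anti to the C9 branch when the C8 hydrogen eclipses the alkene (A(1,3) strain).

Step 11
Reactants: 17 syn homoallylic alcohol
Product: 18 (6R)-benzoate (6R,7S)
Conditions: PhCO2H, PPh3, DIAD, THF, 0 °C to rt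
Reagents that add atoms: benzoic acid, O=C(O)c1ccccc1
Why: Mitsunobu reaction with benzoic acid should invert C6 by SN2 displacement, which corrects C6 to the target configuration and installs the allylic leaving group for the key step.

Step 12
Reactants: 18 (6R)-benzoate
Product: 19 C1,C10-diol
Conditions: PPTS, MeOH, 45 °C
Reagents that add atoms: none
Why: Acid-catalysed transacetalisation in methanol should remove the terminal acetonide while the hindered secondary silyl ether, both esters and the alkenylboronate survive.

Step 13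
Reactants: 19 C1,C10-diol
Product: 20 C2-iodoalkyne diol
Conditions: N-iodosuccinimide, AgNO3 (10 mol%), acetone, rt, dark
Reagents that add atoms: N-iodosuccinimide, O=C1CCC(=O)N1I
Why: Silver-catalysed iodination of the terminal alkyne runs through the silver acetylide and should not affect the alkenylboronate, which needs base activation to react with electrophiles.

Step 14
Reactants: 20 C2-iodoalkyne diol
Product: 21 α-hydroxy aldehyde (C1 aldehyde; O10–H free)
Conditions: IBX, DMSO, rt
Reagents that add atoms: none
Why: IBX should oxidise the primary alcohol of the 1,2-diol to the aldehyde without glycol cleavage; the aldehyde has no α-hydrogen and cannot epimerise.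

Step 15
Reactants: 21 α-hydroxy aldehyde
Product: 22 ten-membered enyne diol (C1–C2 bond closed; C1 carbinol epimers)
Conditions: CrCl2 (8 equiv), NiCl2 (2 mol%), THF, rt, syringe-pump addition (0.002 M)
Reagents that add atoms: none
Why: Intramolecular Nozaki–Hiyama–Kishi alkynylation: the iodoalkyne becomes an alkynylchromium species that should add chemoselectively to the aldehyde under high dilution to close the ten-membered ring; the new C1 stereocentre is removed in step 16.

Step 16
Reactants: 22 ten-membered enyne diol
Product: 24 bicyclic furanone (3,10-epoxy bridge; C6 benzoate; C7 C(Bpin)=CH2), via cyclic ynone 23 (not isolated)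
Conditions: IBX, EtOAc, 70 °C; filter; then Ph3PAuNTf2 (5 mol%), rt
Reagents that add atoms: none
Why: IBX should oxidise the propargylic alcohol to the ynone, and monovalent-gold activation of the alkyne triggers 5-endo-dig addition of the C10 hydroxyl to C3, giving the 3(2H)-furanone and releasing the strain of the cyclic alkyne (cycloisomerisation of a hydroxy-ynone).

Step 17
Reactants: 24 bicyclic furanone
Product: 27 9-O-TBS ether of the target (α-methylene-γ-lactone closed), via alkenylborate 25 (not isolated), via potassium carboxylate 26 (not isolated)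
Conditions: KOtBu (1.1 equiv), THF, 0 °C; then (IPr)CuCl (10 mol%), Pd(PPh3)4 (5 mol%), CO2 (1 atm), 60 °C
Reagents that add atoms: carbon dioxide, O=C=O
Why: Proposed new method: the alkenylborate 25 transmetalates to an (IPr)Cu–alkenyl species, CO2 inserts into the Cu–C(sp2) bond to give carboxylate 26 (closest known type: NHC–copper-catalysed carboxylation of alkenylboronic esters), and zerovalent palladium ionises the C6 benzoate to an η3-allyl complex over C4–C5–C6 that the tethered carboxylate oxygen attacks (closest known type: Tsuji–Trost allylic O-alkylation/lactonisation); what is new is the relay of the two cycles in one flask. The γ-lactone closes by 5-exo attack of the carboxylate oxygen on the C6 terminus of the allyl unit. C6 is the only stereocentre formed: ionisation anti to the benzoate and outer-sphere attack anti to palladium give net retention, so the (6R) benzoate from step 11 becomes the trans-fused (6R) lactone, with the C7 centre that carries the tether directing the oxygen to that face. Regioselectivity (C6 over C4) should follow from the five- versus seven-membered ring and from C4 being fully substituted and conjugated to the furanone; the Z C4=C5 geometry cannot isomerise because the allyl unit is locked in the bicyclic ten-membered ring. Chemoselectivity (CO2 capture before alkenyl–allyl C–C coupling) should follow from fast CO2 insertion of the copper alkenyl under CO2 saturation and from the strain of any ring that direct C11–C6 or C11–C4 coupling would form; ionisation of the benzoate is reversible, so the allyl complex can wait for the carboxylate.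

Step 18
Reactants: 27 9-O-TBS ether of the target
Product: 28 CNP0146060.1
Conditions: HF·pyridine, pyridine, THF, 0 °C to rt
Reagents that add atoms: none
Why: Fluoride-mediated desilylation under mildly acidic conditions should free O9–H without acyl migration from O8 to O9 or conjugate addition to the α-methylene lactone.

**Compound list**

1 | 2-C-methyl-D-ribono-1,4-lactone | O=C1[C@](C)(O)[C@H](O)[C@@H](CO)O1 | starting material
2 | 3,5-di-O-(tert-butyldimethylsilyl)-2-C-methyl-D-ribono-1,4-lactone | O=C1[C@](C)(O)[C@H](O[Si](C)(C)C(C)(C)C)[C@@H](CO[Si](C)(C)C(C)(C)C)O1 | intermediate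
3 | 3-O-(tert-butyldimethylsilyl)-2-C-methyl-D-ribono-1,4-lactone | O=C1[C@](C)(O)[C@H](O[Si](C)(C)C(C)(C)C)[C@@H](CO)O1 | intermediate
4 | 3-O-TBS-2-C-methyl-D-ribo-pentodialdono-1,4-lactone (C7 aldehyde of 3) | O=C1[C@](C)(O)[C@H](O[Si](C)(C)C(C)(C)C)[C@@H](C=O)O1 | intermediate
5 | ethynyl carbinol: lactone 3 with C7H(OH)–C≡CH in place of CH2OH, both C7 epimers | O=C1[C@](C)(O)[C@H](O[Si](C)(C)C(C)(C)C)[C@@H](C(O)C#C)O1 | intermediate
6 | 1-alkyl-1-(2-nitrobenzenesulfonyl)hydrazine from 5 (nitrogen on C7) | O=C1[C@](C)(O)[C@H](O[Si](C)(C)C(C)(C)C)[C@@H](C(C#C)N(N)S(=O)(=O)c2ccccc2[N+](=O)[O-])O1 | intermediate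
7 | propargylic monoalkyl diazene (C7–N=NH) | O=C1[C@](C)(O)[C@H](O[Si](C)(C)C(C)(C)C)[C@@H](C(C#C)N=N)O1 | intermediate
8 | allenyl lactone: lactone 3 with CH=C=CH2 (C7=C11=C13) in place of CH2OH | O=C1[C@](C)(O)[C@H](O[Si](C)(C)C(C)(C)C)[C@@H](C=C=C)O1 | intermediate
9 | allenyl triol: open chain C1H2OH–C10(CH3)(OH)–C9H(OTBS)–C8H(OH)–CH=C=CH2, D-ribo configuration | OC[C@](C)(O)[C@H](O[Si](C)(C)C(C)(C)C)[C@H](O)C=C=C | intermediate
10 | C1,C10-O-isopropylidene acetal of 9 (C8–OH free) | CC1(C)OC[C@](C)(O1)[C@H](O[Si](C)(C)C(C)(C)C)[C@H](O)C=C=C | intermediate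
11 | (R)-2-methylbutanoic acid | CC[C@@H](C)C(=O)O | starting material
12 | allenyl ester: C8 (R)-2-methylbutanoate of 10 with inverted C8 (C8, C9, C10 as in the target) | CC1(C)OC[C@](C)(O1)[C@H](O[Si](C)(C)C(C)(C)C)[C@@H](OC(=O)[C@H](C)CC)C=C=C | intermediate
13 | (Z)-3-methylpent-2-en-4-yn-1-ol | OC/C=C(/C)C#C | starting material
14 | (Z)-3-methylpent-2-en-4-ynal | O=C/C=C(/C)C#C | intermediate
15 | (Z)-bis(pinacolboronate): 12 with C7H=C11(Bpin)–C13H2Bpin, C8 cis to C13 | CC1(C)OC[C@](C)(O1)[C@H](O[Si](C)(C)C(C)(C)C)[C@@H](OC(=O)[C@H](C)CC)/C=C(\CB2OC(C)(C)C(C)(C)O2)B3OC(C)(C)C(C)(C)O3 | intermediate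
16 | O6-pinacolboryl syn adduct of 15 and 14 | CC1(C)OC[C@](C)(O1)[C@H](O[Si](C)(C)C(C)(C)C)[C@@H](OC(=O)[C@H](C)CC)[C@H]([C@@H](OB2OC(C)(C)C(C)(C)O2)/C=C(/C)C#C)C(=C)B3OC(C)(C)C(C)(C)O3 | intermediate
17 | syn homoallylic alcohol (6S,7S): C6–OH, C7–C11(Bpin)=C13H2, Z-C4=C5, terminal alkyne C2≡C3 | CC1(C)OC[C@](C)(O1)[C@H](O[Si](C)(C)C(C)(C)C)[C@@H](OC(=O)[C@H](C)CC)[C@H]([C@@H](O)/C=C(/C)C#C)C(=C)B2OC(C)(C)C(C)(C)O2 | intermediate
18 | (6R)-benzoate of 17 with inverted C6 (6R,7S) | CC1(C)OC[C@](C)(O1)[C@H](O[Si](C)(C)C(C)(C)C)[C@@H](OC(=O)[C@H](C)CC)[C@H]([C@H](OC(=O)c2ccccc2)/C=C(/C)C#C)C(=C)B3OC(C)(C)C(C)(C)O3 | intermediate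
19 | C1,C10-diol of 18 | OC[C@](C)(O)[C@H](O[Si](C)(C)C(C)(C)C)[C@@H](OC(=O)[C@H](C)CC)[C@H]([C@H](OC(=O)c1ccccc1)/C=C(/C)C#C)C(=C)B2OC(C)(C)C(C)(C)O2 | intermediate
20 | C2-iodoalkyne of 19 | OC[C@](C)(O)[C@H](O[Si](C)(C)C(C)(C)C)[C@@H](OC(=O)[C@H](C)CC)[C@H]([C@H](OC(=O)c1ccccc1)/C=C(/C)C#CI)C(=C)B2OC(C)(C)C(C)(C)O2 | intermediate
21 | C1 aldehyde of 20 (α-hydroxy aldehyde) | O=C[C@](C)(O)[C@H](O[Si](C)(C)C(C)(C)C)[C@@H](OC(=O)[C@H](C)CC)[C@H]([C@H](OC(=O)c1ccccc1)/C=C(/C)C#CI)C(=C)B2OC(C)(C)C(C)(C)O2 | intermediate
22 | ten-membered enyne diol: C1–C2 bond closed, C1 carbinol epimers, C2≡C3, Z-C4=C5 | OC1[C@](C)(O)[C@H](O[Si](C)(C)C(C)(C)C)[C@@H](OC(=O)[C@H](C)CC)[C@H]([C@H](OC(=O)c2ccccc2)/C=C(/C)C#C1)C(=C)B3OC(C)(C)C(C)(C)O3 | intermediate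
23 | ten-membered hydroxy-ynone (C1 ketone of 22) | O=C1[C@](C)(O)[C@H](O[Si](C)(C)C(C)(C)C)[C@@H](OC(=O)[C@H](C)CC)[C@H]([C@H](OC(=O)c2ccccc2)/C=C(/C)C#C1)C(=C)B3OC(C)(C)C(C)(C)O3 | intermediate
24 | bicyclic 3(2H)-furanone (3,10-epoxygermacra-2,4-dien-1-one) with C6 benzoate, C7 C(Bpin)=CH2, C8 (R)-2-methylbutanoate, C9 OTBS | O=C1[C@](C)(O2)[C@H](O[Si](C)(C)C(C)(C)C)[C@@H](OC(=O)[C@H](C)CC)[C@H]([C@H](OC(=O)c3ccccc3)/C=C(/C)C2=C1)C(=C)B4OC(C)(C)C(C)(C)O4 | intermediate
25 | potassium tert-butoxy(pinacolato)alkenylborate of 24 | O=C1[C@](C)(O2)[C@H](O[Si](C)(C)C(C)(C)C)[C@@H](OC(=O)[C@H](C)CC)[C@H]([C@H](OC(=O)c3ccccc3)/C=C(/C)C2=C1)C(=C)[B-]4(OC(C)(C)C)OC(C)(C)C(C)(C)O4.[K+] | intermediate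
26 | potassium acrylate (C11–CO2K, C12 from CO2) with C6 benzoate intact | O=C1[C@](C)(O2)[C@H](O[Si](C)(C)C(C)(C)C)[C@@H](OC(=O)[C@H](C)CC)[C@H]([C@H](OC(=O)c3ccccc3)/C=C(/C)C2=C1)C(=C)C(=O)[O-].[K+] | intermediate
27 | 9-O-TBS ether of the target | O=C1[C@](C)(O2)[C@H](O[Si](C)(C)C(C)(C)C)[C@@H](OC(=O)[C@H](C)CC)[C@@H]3[C@H](OC(=O)C3=C)/C=C(/C)C2=C1 | intermediate
28 | CNP0146060.1: (6R,7S,8S,9R,10R)-9-hydroxy-8-[(2R)-2-methylbutanoyloxy]-1-oxo-3,10-epoxygermacra-2,4(Z),11(13)-trien-6,12-olide | C=C1C(=O)O[C@@H]2/C=C(/C)C3=CC(=O)[C@](C)(O3)[C@H](O)[C@@H](OC(=O)[C@H](C)CC)[C@@H]12 | target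

**Step count and risks**

Total step count: 18. Longest linear sequence: 17 steps (steps 1–8 and 10–18, from 1).

Steps most likely to fail:

1. Step 17 (the proposed new method). The two catalytic cycles may interfere: alkenyl transfer to palladium followed by C–C coupling, β-hydride elimination of the allyl complex to a diene, or protodeboronation may outrun CO2 capture. The fallback sets out from 24 and comes back at 27. The relay is given up and its two halves, each a known reaction, are run apart. 24 is carboxylated without palladium ((IPr)CuCl, KOtBu, CO2, THF, 60 °C; aqueous HCl work-up) to the 2-substituted acrylic acid F1, whose allylic benzoate stays untouched. The isolated acid is then cyclised with Pd(PPh3)4 and Et3N in THF (Tsuji–Trost lactonisation, net retention at C6) to 27.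

2. Step 10. Facial selectivity at C7 may be insufficient, since the C8 centre is the only control element, and the hindered (Z)-allylboronate may add sluggishly. The fallback sets out from 12 and comes back at 17. Bis(boronate) 15 is isolated after the diboration and the allylboration is moved from substrate control to catalyst control: a chiral BINOL-derived phosphoric acid (TRIP, the enantiomer matched to the substrate) activates the boronate oxygen and fixes the aldehyde face in the chair transition state in toluene at −30 °C. The C6/C7 pair then no longer relies on the bias of C8, and no new compound arises (F0).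

3. Step 15. Oligomerisation or reductive loss of iodine may compete with closure of the strained ten-membered enyne. The fallback sets out from 19 and comes back at 22. The organochromium route is replaced by a zinc acetylide made by C–H metalation: 19 is oxidised with IBX directly to the alkynyl hydroxy-aldehyde F2, which is cyclised with Zn(OTf)2 and Et3N in toluene under high dilution (amine-promoted zinc alkynylation of an aldehyde). This avoids the C–I bond altogether and rejoins the route before step 16.

Further compounds
F1 | step 17 | 2-substituted acrylic acid (C11–CO2H) with C6 benzoate intact | O=C1[C@](C)(O2)[C@H](O[Si](C)(C)C(C)(C)C)[C@@H](OC(=O)[C@H](C)CC)[C@H]([C@H](OC(=O)c3ccccc3)/C=C(/C)C2=C1)C(=C)C(=O)O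
F0 | step 10 | none | none
F2 | step 15 | alkynyl hydroxy-aldehyde (C1 aldehyde of 19, terminal alkyne) | O=C[C@](C)(O)[C@H](O[Si](C)(C)C(C)(C)C)[C@@H](OC(=O)[C@H](C)CC)[C@H]([C@H](OC(=O)c1ccccc1)/C=C(/C)C#C)C(=C)B2OC(C)(C)C(C)(C)O2
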